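## Structural features

Compound 9 is a single carbocycle, a cyclopent-2-en-1-one (ketone C1, alkene C2=C3) with no second ring. C4 carries a secondary acetate, C5 is a fully substituted carbinol carbon, and C5 is bonded to C6, which carries the second acetate and an unbranched tetradecyl chain. The three stereocentres are contiguous: C4 (R), C5 (S), C6 (S). The C4 acetate is trans to the C5 hydroxyl and cis to the side chain, and O5 and O6 are related as the two oxygens that a suprafacial addition places on one face of an E-configured C5=C6 bond. The molecule is fragile in several ways: C3 is a Michael acceptor; C4–H is γ to the ketone, so base can epimerise it or isomerise the γ-oxy enone; C1/C5 form an α-ketol; C1/C5/C6 become a retro-aldol-prone β-hydroxy ketone once O6 is free; both acetates can migrate or hydrolyse. The carbon skeleton is simple, and the real difficulty is fixing the absolute configuration of C4 on a nearly flat ring and relaying it to the oxygenated quaternary C5 and to C6 without strong acid or base. The feature exploited is that the oxygens on C1 and C4 are 1,4-related across C2=C3 and flank C5, the only branching carbon. This is the pattern left when one molecule of oxygen is added across the ring diene of a 6-alkylfulvene and the peroxide bridge is opened by base, while the exocyclic C5=C6 bond survives to receive O5 and O6.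

## Logic of the disconnections

**9 ⇒ 8.** The acyl–oxygen bond at O6 is cut. O6 and O5 are best introduced together, so the C6 ester must come last. This removes a two-carbon appendage and exposes a 1,2-diol. The forward acylation must pick the secondary O6 over the tertiary O5 under conditions mild enough for a β-hydroxy ketone; acetyl exchange between O4 and O6 is harmless because both end as acetates.

**8 ⇒ 7.** The C5–O and C6–O bonds are cut together. The two hydroxyls are syn partners on adjacent carbons, the retron of a suprafacial dihydroxylation, and the C4 acetate trans to O5 can steer the face. Two stereocentres disappear and a planar cross-conjugated dienone with one stereocentre remains. The forward step needs site selectivity (exocyclic over ring alkene), attack anti to the acetate, and geometrically pure E alkene, since the Z isomer would give the C6 epimer.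

**7 ⇒ 6.** The acyl–oxygen bond at O4 is cut. The free carbinol is what the oxygenation delivers, and putting the acetate on early lets one group serve as both target functionality and steering element, so no protecting group is needed. The acylation must not disturb C4, which is γ to the ketone.

**6 ⇒ 3 (through 5 and 4).** The C1–O and C4–O bonds are cut, both oxygens coming from one oxygen molecule. Their 1,4-relationship across C2=C3 is the retron of diene oxygenation followed by base-induced peroxide cleavage. All heteroatoms and the last stereocentre are removed, leaving a hydrocarbon that already holds all twenty skeletal carbons. The forward step must favour [4+2] addition at the ring diene, must choose the same-sense bridgehead proton in both enantiomers of 4 so that 5 and 6 share the 4R configuration, must outrun the thermal rearrangement of 4, and must be followed by convergence of 5 onto 6.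

**3 ⇒ 1 + 2.** The C5=C6 bond is cut. This is the condensation retron of a CH-acidic diene with an aldehyde and leads to two purchasable materials. The aldehyde is enolisable, so mild aminocatalysis is required, and 3 is labile and must be used fresh.

## Other disconnections considered

**Alternative 1:** The cut is the C1–C2 bond of the enone. In the forward sense the 4-alkynal A1 would be cyclised by intramolecular trans-hydroacylation with the cationic rhodium catalyst [Rh(dppe)]2(BF4)2 to the spiro-acetonide cyclopentenone A2. A1 has the formyl carbon C1 on the quaternary C5, the C5/C6 diol as an acetonide, C4 as a silyl ether and a trimethylsilyl-capped C2≡C3.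
- In its favour: the ring-forming event creates no stereocentre, so C4, C5 and C6 can be secured beforehand in an open chain, and the reaction class is established for 4-alkynals. On precedent and on stereochemical certainty of the key step this plan is the better one.
- Against it: A1 is a neopentyl aldehyde on a quaternary carbon flanked by two oxygenated carbons. It would be prone to decarbonylation at rhodium and laborious to assemble in enantiopure form. A2 would still need protodesilylation at C2, acid cleavage of the acetonide next to a γ-oxy enone, desilylation and two selective acetylations.
- Comparison: structurally it builds the ring last from a long protected chain, whereas the chosen plan obtains ring and skeleton in one condensation. Mechanistically it is safer. In step economy it should need well over twice the five steps of the chosen plan and three protecting groups against none.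

**Alternative 2:** The cut is the C1–C5 ring bond together with the C6–O bond. In the forward sense the nitro compound A3 would be dehydrated with phenyl isocyanate and triethylamine to a nitrile oxide, which would add across the tethered Z-enol ether to give the cyclopenta-fused isoxazoline A4.
- In its favour: the reaction class is known, and the suprafacial addition transcribes alkene geometry into the C5/C6 relationship. This is the same stereochemical logic as the dihydroxylation of the chosen plan, so the two are equal on that point. It also makes the quaternary C5 by C–C bond formation and keeps the retro-aldol-prone β-hydroxy ketone masked as the isoxazoline until late, on which it is the better.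
- Against it: A4 is saturated at C2–C3, so the enone would have to be introduced late on a β-hydroxy ketone. The N–O bond must be cleaved, the benzyl ethers must go before the alkene exists, and three hydroxyls must then be differentiated. A geometrically pure Z-enol ether A3 and facial control from C4 are further burdens.
- Comparison: mechanistically safer than the proposed key step, but structurally it reaches the wrong oxidation level of the ring. It would probably be about three times as long.

**Alternative 3:** The cut is the C4–C5 bond. In the forward sense the furan-derived pyranone lactol A5 would open under triethylamine to the Z-ene-dicarbonyl, enolise toward C5 and close by intramolecular aldol addition onto the C4 aldehyde to give the 4,5-dihydroxycyclopentenone A6. The ring stereocentre of A5 is erased and re-formed.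
- In its favour: the ring contraction is a known type, the product has the enone and all three oxygens in place with O6 already differentiated, and only C6 must be set beforehand. It is the equal of the chosen plan in reaching the enone directly and the better on precedent and on hydroxyl differentiation.
- Against it: C4 and C5 would be controlled only by the exocyclic C6 centre in a reversible aldol, in a basic medium that can also isomerise the γ-hydroxy enone. A5 needs an enantioselective synthesis and an oxidative ring expansion, and A6 needs acetylation, desilylation and a second acetylation.
- Comparison: roughly twice the step count and one protecting group. The stereochemical risk moves from an untested catalyst-controlled step to a substrate-controlled equilibrating aldol.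

Key step: step 2

Assumption: cyclopentadiene is bought as its dimer and cracked by distillation immediately before use; this distillation is treated as preparation of a starting material, not as a step.

Remark on the structures: with the C4 oxygen on the lower ring face, syn-dihydroxylation of the 5E alkene from the upper face gives 5S,6S with O4 trans to O5. The 5Z alkene would give the C6 epimer, so E geometry is obligatory. No structure needed correction, and 3 is kept as the bare hydrocarbon, with only its handling tightened (fresh, cold, under argon).

## Route

**Step 1**
Reactants: 1 cyclopenta-1,3-diene; 2 pentadecanal
Product: 3 5-pentadecylidenecyclopenta-1,3-diene (6-tetradecylfulvene)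
Conditions: pyrrolidine (20 mol%), MeOH–THF, 0 °C → rt, Ar; 1 in 2.5-fold excess
Reagents that add atoms: none
Why: Amine-catalysed fulvene condensation (a variant of the Thiele fulvene synthesis): pyrrolidine turns 2 into an iminium ion, cyclopentadiene adds, and E1cB loss of the amine gives the cross-conjugated fulvene; the excess of 1 suppresses self-aldolisation of 2, and no stereocentre is formed.

**Step 2**
Reactants: 3 5-pentadecylidenecyclopenta-1,3-diene
Product: 6 (4R,5E)-4-hydroxy-5-pentadecylidenecyclopent-2-en-1-one, via racemic fulvene endoperoxide 4 (not isolated), via (4R,5Z)-hydroxy dienone 5 (not isolated)
Conditions: O2, tetraphenylporphyrin (0.5 mol%), 590 nm LED, CH2Cl2, −78 °C; Ar purge, then O-acetylcupreidine (10 mol%), −78 → −40 °C; cold aq. citric acid wash; then I2 (10 mol%), CH2Cl2, rt, daylight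
Reagents that add atoms: dioxygen, O=O
Why: Proposed new method: sensitised singlet oxygen adds suprafacially in a [4+2] sense across the s-cis ring diene of 3 (C1 and C4) to give racemic 4, whose dioxabicycle is only transient, so no ring is closed in the product; the quinuclidine nitrogen of the cinchona catalyst then removes one bridgehead proton with O–O cleavage (Kornblum–DeLaMare), making that carbon the C1 ketone and leaving the other bridgehead as the C4 alkoxide, which is protonated. The closest known reaction types are the triethylamine-induced Kornblum–DeLaMare opening of cyclic-diene endoperoxides and the cinchona-amine desymmetrisation of meso bicyclic endoperoxides; new is the demand that the catalyst treat the two bridgeheads of a racemic, chain-desymmetrised fulvene endoperoxide as if they were enantiotopic. C4 is the only new stereocentre and is set by the catalyst, because the dioxabicyclic core is mirror-symmetric apart from the distant chain, so the phenol–quinuclidine pair should bind the peroxide bridge and take the same-sense bridgehead proton in both enantiomers of 4 (O-acetylcupreidine is the first choice, its pseudoenantiomer O-acetylcupreine the reserve if the sense is the opposite one, judged by Mosher ester analysis). The enantiomer of 4 whose chain leans toward the retained bridgehead gives 6 directly and the other gives 5, both 4R, which makes this a regiodivergent reaction of a racemate. The selectivity needed is catalyst control over the intrinsic preference for the bridgehead proton remote from the chain, together with a cleavage rate that beats the thermal rearrangement of 4, which is why the amine is added cold and only after oxygen has been purged. Preference for [4+2] addition over the ene reaction at C7–H is secured by the locked s-cis diene. After the acid wash has removed the amine, catalytic iodine adds reversibly as an iodine atom to C6 and lets 5 relax to 6, whose chain avoids the carbonyl oxygen, while C4 is untouched because its ionisation is disfavoured by the cross-conjugated carbonyl.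

**Step 3**
Reactants: 6 (4R,5E)-4-hydroxy-5-pentadecylidenecyclopent-2-en-1-one
Product: 7 (1R,5E)-4-oxo-5-pentadecylidenecyclopent-2-en-1-yl acetate
Conditions: Ac2O, pyridine, DMAP (2 mol%), CH2Cl2, 0 °C
Reagents that add atoms: acetic anhydride, CC(=O)OC(C)=O
Why: Standard O-acetylation by acyl transfer to the secondary alcohol; no bond to C4 is broken, so its configuration is retained, and the weak base at 0 °C should avoid γ-deprotonation.

**Step 4**
Reactants: 7 (1R,5E)-4-oxo-5-pentadecylidenecyclopent-2-en-1-yl acetate
Product: 8 (1R,5S)-5-hydroxy-5-[(1S)-1-hydroxypentadecyl]-4-oxocyclopent-2-en-1-yl acetate
Conditions: OsO4 (5 mol%), NMO (1.2 equiv), citric acid (1 equiv), t-BuOH–acetone–H2O, 0 °C → rt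
Reagents that add atoms: osmium tetroxide, O=[Os](=O)(=O)=O; N-methylmorpholine N-oxide, C[N+]1([O-])CCOCC1; water, O
Why: Upjohn syn-dihydroxylation: OsO4 should add to the more electron-rich trisubstituted exocyclic C5=C6 rather than the disubstituted ring alkene, and from the face opposite the C4 acetate (the C4–H side), so O5 ends trans to O4 (5S); because the addition is suprafacial on the E alkene, C6 emerges S. Citric acid keeps the medium acidic, which aids turnover on electron-poor alkenes and protects the β-hydroxy ketone from retro-aldol cleavage.

**Step 5**
Reactants: 8 (1R,5S)-5-hydroxy-5-[(1S)-1-hydroxypentadecyl]-4-oxocyclopent-2-en-1-yl acetate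
Product: 9 (1S)-1-[(1S,5R)-5-acetoxy-1-hydroxy-2-oxocyclopent-3-en-1-yl]pentadecyl acetate
Conditions: Ac2O, pyridine, DMAP (5 mol%), CH2Cl2, 0 °C → rt
Reagents that add atoms: acetic anhydride, CC(=O)OC(C)=O
Why: Nucleophile-catalysed acetylation of the only secondary hydroxyl; the tertiary C5 hydroxyl, flanked by the ketone and two oxygenated carbons, should react far more slowly, acetyl exchange between O4 and O6 is harmless because both end as acetates, and no stereocentre is touched.

## Compound list

1 | cyclopenta-1,3-diene | C1C=CC=C1 | starting material
2 | pentadecanal | CCCCCCCCCCCCCCC=O | starting material
3 | 5-pentadecylidenecyclopenta-1,3-diene (6-tetradecylfulvene) | CCCCCCCCCCCCCCC=C1C=CC=C1 | intermediate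
4 | racemic 7-pentadecylidene-2,3-dioxabicyclo[2.2.1]hept-5-ene (not isolated) | CCCCCCCCCCCCCCC=C1C2C=CC1OO2 | intermediate
5 | (4R,5Z)-4-hydroxy-5-pentadecylidenecyclopent-2-en-1-one (not isolated) | CCCCCCCCCCCCCC/C=C1\C(=O)C=C[C@H]1O | intermediate
6 | (4R,5E)-4-hydroxy-5-pentadecylidenecyclopent-2-en-1-one | CCCCCCCCCCCCCC/C=C1/C(=O)C=C[C@H]1O | intermediate
7 | (1R,5E)-4-oxo-5-pentadecylidenecyclopent-2-en-1-yl acetate | CCCCCCCCCCCCCC/C=C1/C(=O)C=C[C@H]1OC(C)=O | intermediate
8 | (1R,5S)-5-hydroxy-5-[(1S)-1-hydroxypentadecyl]-4-oxocyclopent-2-en-1-yl acetate | CCCCCCCCCCCCCC[C@H](O)[C@@]1(O)C(=O)C=C[C@H]1OC(C)=O | intermediate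
9 | (1S)-1-[(1S,5R)-5-acetoxy-1-hydroxy-2-oxocyclopent-3-en-1-yl]pentadecyl acetate | CCCCCCCCCCCCCC[C@H](OC(C)=O)[C@@]1(O)C(=O)C=C[C@H]1OC(C)=O | target

## Step count and least certain steps

Total step count: 5. Longest linear sequence: 5 steps (from 1 or 2 to 9).

**Step 2 (key step, the proposed new method).** The most likely failure is loss of catalyst control in the enantiomer of 4 whose chain leans toward the bridgehead the catalyst is meant to deprotonate. That proton sits next to the chain, so the amine may take the unhindered proton instead, which feeds 4S material into the E series and erodes enantiopurity after convergence. Also possible are thermal rearrangement of 4 outrunning a slow cleavage at −40 °C, amine-induced isomerisation of the γ-hydroxy enone if the mixture warms before the acid wash, and incomplete Z-to-E convergence. As a check, the E and Z fractions of an aliquot would be analysed separately before iodine is added; if only one enantiomer of 4 reacts cleanly, the step would be run as a kinetic resolution.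

Fallback with known chemistry, setting out from 3: the same photooxygenation followed by triethylamine at −78 → −30 °C (achiral Kornblum–DeLaMare opening) should give racemic (5Z)-4-hydroxy-5-pentadecylidenecyclopent-2-en-1-one F1 and racemic (5E)-4-hydroxy-5-pentadecylidenecyclopent-2-en-1-one F2. Catalytic iodine converges F1 onto F2. A lipase-mediated kinetic resolution (Candida antarctica lipase B, vinyl acetate, MTBE, rt) is then expected, by the empirical size rule for lipase acylation of secondary alcohols, to acetylate the R enantiomer and give 7 directly. The unreacted (4S,5E)-4-hydroxy-5-pentadecylidenecyclopent-2-en-1-one F3 is removed by chromatography. The fallback comes back to the route at 7 and makes step 3 unnecessary, at the cost of at most half of the material at a cheap stage.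

**Step 4.** The most likely failures are poor facial selectivity, because an acetate is only a modest shield, and competing osmylation of the ring alkene C2=C3. Acetyl migration or retro-aldol cleavage of the product during a slow reaction is also possible.

Fallback, setting out from 6: silylation (TBSCl, imidazole, DMF) gives (4R,5E)-4-(tert-butyldimethylsilyloxy)-5-pentadecylidenecyclopent-2-en-1-one F4, whose bulkier group blocks the lower face more decisively. The same osmylation should give (4R,5S)-4-(tert-butyldimethylsilyloxy)-5-hydroxy-5-[(1S)-1-hydroxypentadecyl]cyclopent-2-en-1-one F5. Buffered HF·pyridine in THF at 0 °C (no basic fluoride) releases (4R,5S)-4,5-dihydroxy-5-[(1S)-1-hydroxypentadecyl]cyclopent-2-en-1-one F6. Ac2O/pyridine then acetylates both secondary hydroxyls at once, and the fallback comes back to the route at 9, one step longer than the main line. If the ring alkene competes, ligand-accelerated osmylation with (DHQ)2PHAL, the ligand that the face-selection mnemonic of the asymmetric dihydroxylation pairs with the upper face of this E alkene, would be added to the same sequence.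

**Step 1.** The most likely failures are self-aldolisation of the enolisable aldehyde, conjugate addition of amine or cyclopentadienyl units to the product, and oligomerisation or double-bond migration of the fulvene during isolation.

Fallback, setting out from 1: condensation with N,N-dimethylformamide dimethyl acetal gives 6-(dimethylamino)fulvene F7 (also a catalogue compound). Tetradecyllithium F8, made from 1-bromotetradecane and lithium metal in Et2O, adds to C6 to give lithium [1-(dimethylamino)pentadecyl]cyclopentadienide F9. On aqueous work-up F9 loses dimethylamine, and the fallback comes back to the route at 3. This forms C6–C7 instead of C5=C6 and takes the enolisable aldehyde out of the synthesis.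

**Step 3.** The most likely failure is erosion of C4 through amine-mediated γ-deprotonation, or conjugate addition of the nucleophilic catalyst to the cross-conjugated dienone.

Fallback, setting out from 6: enzymatic transesterification (Candida antarctica lipase B, vinyl acetate, MTBE, rt) transfers the acetyl group at neutral pH without any amine and, being enantiomer-selective, should also raise the enantiopurity. It comes back to the route at 7 and makes no new compound (F0).

## Further compounds

F1 | step 2 | racemic (5Z)-4-hydroxy-5-pentadecylidenecyclopent-2-en-1-one | CCCCCCCCCCCCCC/C=C1\C(=O)C=CC1O
F2 | step 2 | racemic (5E)-4-hydroxy-5-pentadecylidenecyclopent-2-en-1-one | CCCCCCCCCCCCCC/C=C1/C(=O)C=CC1O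
F3 | step 2 | (4S,5E)-4-hydroxy-5-pentadecylidenecyclopent-2-en-1-one | CCCCCCCCCCCCCC/C=C1/C(=O)C=C[C@@H]1O
F4 | step 4 | (4R,5E)-4-(tert-butyldimethylsilyloxy)-5-pentadecylidenecyclopent-2-en-1-one | CCCCCCCCCCCCCC/C=C1/C(=O)C=C[C@H]1O[Si](C)(C)C(C)(C)C
F5 | step 4 | (4R,5S)-4-(tert-butyldimethylsilyloxy)-5-hydroxy-5-[(1S)-1-hydroxypentadecyl]cyclopent-2-en-1-one | CCCCCCCCCCCCCC[C@H](O)[C@@]1(O)C(=O)C=C[C@H]1O[Si](C)(C)C(C)(C)C
F6 | step 4 | (4R,5S)-4,5-dihydroxy-5-[(1S)-1-hydroxypentadecyl]cyclopent-2-en-1-one | CCCCCCCCCCCCCC[C@H](O)[C@@]1(O)C(=O)C=C[C@H]1O
F7 | step 1 | 6-(dimethylamino)fulvene | CN(C)C=C1C=CC=C1
F8 | step 1 | tetradecyllithium | [Li]CCCCCCCCCCCCCC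
F9 | step 1 | lithium [1-(dimethylamino)pentadecyl]cyclopentadienide | CCCCCCCCCCCCCCC(N(C)C)[c-]1cccc1.[Li+]
F0 | step 3 | none | none
A1 | alternative 1 | 4-[1-(tert-butyldimethylsilyloxy)-3-(trimethylsilyl)prop-2-yn-1-yl]-2,2-dimethyl-5-tetradecyl-1,3-dioxolane-4-carbaldehyde, configured as in the SMILES | CCCCCCCCCCCCCC[C@@H]1OC(C)(C)O[C@]1(C=O)[C@H](O[Si](C)(C)C(C)(C)C)C#C[Si](C)(C)C
A2 | alternative 1 | 9-(tert-butyldimethylsilyloxy)-2,2-dimethyl-4-tetradecyl-7-(trimethylsilyl)-1,3-dioxaspiro[4.4]non-7-en-6-one, configured as in the SMILES | CCCCCCCCCCCCCC[C@@H]2OC(C)(C)O[C@@]21C(=O)C([Si](C)(C)C)=C[C@H]1O[Si](C)(C)C(C)(C)C
A3 | alternative 2 | (5Z)-4,5-bis(benzyloxy)-1-nitroicos-5-ene, C4 configured as in the SMILES | CCCCCCCCCCCCCC/C=C(\OCc1ccccc1)[C@H](OCc1ccccc1)CCC[N+](=O)[O-]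
A4 | alternative 2 | cyclopenta-fused 2-isoxazoline with benzyloxy groups on C4 and C5 and tetradecyl on C6 (target numbering), configured as in the SMILES | CCCCCCCCCCCCCC[C@H](O3)[C@@]1(OCc2ccccc2)C(=N3)CC[C@H]1OCc4ccccc4
A5 | alternative 3 | 6-hydroxy-2-[1-(tert-butyldimethylsilyloxy)pentadecyl]-2H-pyran-3(6H)-one, side-chain centre configured as in the SMILES, ring centres unspecified | CCCCCCCCCCCCCC[C@H](O[Si](C)(C)C(C)(C)C)C1OC(O)C=CC1=O
A6 | alternative 3 | 4,5-dihydroxy-5-[1-(tert-butyldimethylsilyloxy)pentadecyl]cyclopent-2-en-1-one, configured as in the SMILES | CCCCCCCCCCCCCC[C@H](O[Si](C)(C)C(C)(C)C)[C@@]1(O)C(=O)C=C[C@H]1O
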